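The constants stand for no real mixture; the run is a simulation.

The leftover I worried about when I handed over the bench was substrate in two forms, free and dormant, so my note began with how to count it.

all flasks: reagent 0.100 M

|  | substrate | remark | time |
|---|---|---|---|
| beta | 0.050 M | a single well-mixed tank run continuously and read at steady state, 250 h in it on average |  |
| alpha | 0.050 M | a closed flask charged with all of it at once and left for 25 h | 25 h |
| theta | 0.050 M (fed, over 25.0 h) | all but substrate at the start; substrate goes in evenly over 25.0 h, the run ends at 25 h | 25 h |
| epsilon | 0.050 M | one stirred flow tank at steady state, fed with the mixture as stated, mean residence time 25 h |  |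

- the set-up with the highest amount of intermediate at the outlet or at the end, in percent of the substrate put in ("none" if the first two lie within 2 percentage points) (beta / alpha / theta / epsilon / none)
- amount of intermediate at the outlet or at the end, in percent of the substrate put in, beta
- amount of intermediate at the outlet or at the end, in percent of the substrate put in, alpha
- amount of intermediate at the outlet or at the end, in percent of the substrate put in, theta
- amount of intermediate at the outlet or at the end, in percent of the substrate put in, epsilon

    substrate ⇌ dormant form (K1 = 0.505, k1 = 0.00570 min⁻¹)
    target ⇌ isomer of the product (K2 = 4.92, k2 = 3.21 × 10⁻⁴ min⁻¹)
    intermediate ⇌ target (K3 = 0.479, k3 = 0.00105 min⁻¹)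
    substrate + reagent → intermediate (k4 = 0.0181 L mol⁻¹ min⁻¹)

In alpha, the closed flask, substrate and dormant form exchange with a relaxation half-life of 0.680 h, shorter than the 6.4 h half-life of substrate by its step with reagent alone, at the charged amounts. So I counted both forms as one pool, of which a share 1/(1+K1), with K1 = 0.505, is free. Multiplying 0.0181 L mol⁻¹ min⁻¹ by that share gave the pooled rate constant 0.722 L mol⁻¹ h⁻¹, the constant at which the whole pool meets reagent.

Reagent starts at twice the substrate and falls mole for mole with it, so the second-order integral over 25 h leaves 25.5% of the pool, and 74.5% has gone forward. Intermediate and target relax in 3.56 h, short against the run and faster than target and isomer, at 29.9 h. I therefore split the made material as if that pair stood at equilibrium, leaving the isomer out, with K3 = 0.479, which gives intermediate 67.6% of it. That came to 50.4% in alpha, and my reckoning stopped there. My note said to leave the reagent charge as it is, the pool's pace being the pooled constant times reagent.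

The forecast gave 36.5% for beta, 50.3% for alpha, 38% for theta and 38.4% for epsilon, and chose alpha: “it starts with the full substrate and reagent concentrations”.

The simulation also put alpha ahead, with 50.7%, against 36.5% for beta, 37.0% for theta and 38.4% for epsilon.

At the end of alpha, substrate and dormant form held 25.6% against my pool of 25.5%. Intermediate was still being made 1.59 times faster than it was used, each step taken net, and target stood at 0.372 of intermediate, less than the 0.479 of my split. The neighbour is alpha with 0.060 M of reagent. There the pooled rate constant leaves 45.7% of the pool, which puts 36.7% in intermediate. That neighbour gave 37.5% intermediate, with substrate and dormant form together at 45.6% and 55% of its reagent left.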